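The number I started from was 144 µM·min, the dose D·t of ash: the enzyme D charged (36 µM) times the 4.0 min it works on Z to give G. East looks nearly the same, with D at 37 µM, but its last reading at 3.00 min stands at a dose of 111 µM·min. With Z and Q charged alike, I took dose as a rough clock: south-west at 2.00 min and east at 1.33 min read Z at 72.1% and 72.3%, at doses of 52.0 µM·min and 49.2 µM·min, which are close but not equal. So I expected ash, with a dose larger than east's, to end below east's reading of 52.3% of Z.

Over east's last stretch Z fell from 72.3% to 52.3%, which gives 132 µM·min. This is the halving dose H, the dose that halves Z at that level of Z, a local pseudo-first-order half-life times D. From east's start to 1.33 min the same count reads 105 µM·min, less, so I used the late value. Ash lies 0.250 halvings past east's end, which put Z at 44.0% and G, more, at 56.0%. Maple has a dose of 72.0 µM·min, just past north's 66.0 µM·min, where Z read 66.5%. That put Z in maple at 64.4%, so I had Z leading in maple.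

all flasks: Z 0.056 M; Q 20 µM
- north: D 22 µM; run made earlier
- south-west: D 26 µM; run made earlier
- east: D 37 µM; run made earlier
- maple: D 18 µM; time 4.0 min
- ash: D 36 µM; time 4.0 min

- north (time / min: G / %, Z / %): 0.250: 3.3, 96.0; 0.500: 6.9, 93.2; 1.33: 16.8, 82.4; 3.00: 33.1, 66.5
- south-west (time / min: G / %, Z / %): 0.333: 5.3, 94.2; 1.00: 15.3, 85.2; 2.00: 28.4, 72.1; 3.00: 37.5, 62.6
- east (time / min: G / %, Z / %): 0.250: 5.9, 94.3; 0.500: 11.2, 88.4; 1.33: 27.0, 72.3; 3.00: 47.6, 52.3

(standard deviation of a reading: 0.3 percentage points)

- which of these there is most of at the end, counted by the Z in it, maple (Z / G)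
- which of these there is most of at the end, counted by the Z in it, ash (Z / G)
- final amount of the leader among these, as a percentage of the Z charged, in maple
- final amount of the leader among these, as a percentage of the Z charged, in ash

- the analysis behind the earlier runs scatters by 0.3 percentage points, standard deviation

The forecast gave Z leading maple at 64.3% and G leading ash at 55.5%, noting that “The constant sags as conversion grows”.

Maple ended with Z at 64.9%, and ash with G at 54.4% and Z at 45.6%. In ash, D stood at 78.7% of its charge at 2.00 min and 78.7% at 4.00 min, with L holding 21.3%. Counted from east's end to ash's end, the fall in Z reads as H of 166 µM·min, longer than the value I carried.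

    D + Q ⇌ L, settled at all times (K = 22000 L mol⁻¹)
    Z + D → G + D, rate k2*[Z]^3*[D]/(1 + ([Z]/Kh2)^3) (42.0 mM, k = 1.50 × 10⁵ L³ mol⁻³ s⁻¹)

Ash read at 15 min adds 2.38 halvings at that H, which puts Z at 8.74%. The simulated flask holds Z at 21.7%, more, so H in ash went on lengthening as Z fell.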